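Everything rests on disconnecting the C5–C6 bond of the bicyclo[3.1.1]heptane, between the bridgehead remote from the exocyclic methylene and the spiro quaternary carbon shared by the cyclobutane and the tetrahydrofuran ring. The key step closes the cyclobutane by 4-exo-tet alkylation of a nitrile-stabilised carbanion at C6 with a C5 tosylate, creating the quaternary stereocentre stereoconvergently from both C6 epimers; it exploits the 1,3-relationship of C1 and C5 across C7 and the CH2O arm on C6, carried as a nitrile. The precursor is a trans-3,5-disubstituted cyclohexene from (S)-carvone: its isopropenyl group directs a conjugate addition and is then excised (Criegee rearrangement) to the C5–O leaving group.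

Key step: step 6

Remark: core locants follow bicyclo[3.1.1]heptane numbering (C1 bridgehead next to C2(=CH2), C3 carbinol carbon, C5 second bridgehead, C6 spiro carbon, C7 one-carbon bridge); the acyloxy ketal carbon is assumed to equilibrate under mild acid, so its configuration is set thermodynamically in step 9.

Step 1
Reactants: 1 (S)-carvone; 2 4,4-dimethoxybutanenitrile
Product: 5 enol triflate (3R,5S)-3-(1-cyano-3,3-dimethoxypropyl)-2-methyl-5-(prop-1-en-2-yl)cyclohex-1-en-1-yl triflate (both epimers at the cyano-bearing carbon), via lithiated nitrile 3 (not isolated), via lithium enolate 4 (not isolated)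
Conditions: 2, LiN(i-Pr)2, THF, −78 °C; HMPA, then 1, −78 → −30 °C; PhNTf2, −78 → 0 °C
Reagents that add atoms: N-phenylbis(trifluoromethanesulfonimide), O=S(=O)(N(c1ccccc1)S(=O)(=O)C(F)(F)F)C(F)(F)F
Why: Conjugate (Michael) addition of the lithiated nitrile as a solvent-separated ion pair (any 1,2-adduct should revert) occurs by axial attack anti to the C5 isopropenyl group, which sets the new ring stereocentre trans to it, and the regiodefined enolate is captured by O-triflation; the cyano-bearing carbon is left as a mixture on purpose.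

Step 2
Reactants: 5 enol triflate
Product: 7 (3R,5S)-5-acetoxy-3-(1-cyano-3,3-dimethoxypropyl)-2-methylcyclohex-1-en-1-yl triflate, via methoxy hydroperoxide 6 (not isolated)
Conditions: O3, CH2Cl2/MeOH, NaHCO3, −78 °C (Sudan Red 7B end point); then Ac2O, Et3N, DMAP, 0 → 40 °C
Reagents that add atoms: ozone, [O-][O+]=O; methanol, CO
Why: Ozone should cleave only the electron-rich 1,1-disubstituted alkene (the enol triflate is deactivated), and Criegee rearrangement of the peracetate of 6 moves the ring carbon from carbon to oxygen with retention, so the carvone stereocentre survives as a C–O stereocentre while two carbons of the isopropenyl group become the acetyl group.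

Step 3
Reactants: 7 acetoxy enol triflate
Product: 8 (1R,5R)-5-(1-cyano-3,3-dimethoxypropyl)-4-methylcyclohex-3-en-1-yl acetate
Conditions: Pd(OAc)2 (5 mol %), PPh3, HCO2H, n-Bu3N, DMF, 60 °C
Reagents that add atoms: none
Why: Palladium-catalysed formate reduction of the enol triflate (oxidative addition, formate decarboxylation, C–H reductive elimination) leaves the trisubstituted alkene carrying the methyl group that the later ene reaction needs; no stereocentre is involved.

Step 4
Reactants: 8 acetate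
Product: 9 2-[(1R,5R)-5-hydroxy-2-methylcyclohex-2-en-1-yl]-4,4-dimethoxybutanenitrile
Conditions: K2CO3 (cat.), MeOH, 0 °C → rt
Reagents that add atoms: none
Why: Base-catalysed transesterification (methanolysis of the acetate) frees the secondary alcohol with its configuration untouched, and epimerisation next to the nitrile is without consequence.

Step 5
Reactants: 9 alcohol
Product: 10 (1R,5R)-5-(1-cyano-3,3-dimethoxypropyl)-4-methylcyclohex-3-en-1-yl 4-methylbenzenesulfonate
Conditions: TsCl, Et3N, DMAP (cat.), CH2Cl2, 0 °C → rt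
Reagents that add atoms: p-toluenesulfonyl chloride, Cc1ccc(cc1)S(Cl)(=O)=O
Why: O-Sulfonylation (retention) installs a leaving group trans to the side chain, as backside attack requires, and a tosylate has no acidic α-hydrogen to interfere with the strong base of step 6.

Step 6
Reactants: 10 tosylate
Product: 12 (1S,5S,6S)-6-(2,2-dimethoxyethyl)-2-methylbicyclo[3.1.1]hept-2-ene-6-carbonitrile (cyano group syn to the C2=C3 bridge), via lithiated nitrile 11 (not isolated)
Conditions: LiN(i-Pr)2 (1.1 equiv), THF/DMPU, −78 °C → rt, 0.02 M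
Reagents that add atoms: none
Why: Deprotonation next to the nitrile gives a planar N-lithiated keteniminate that displaces the tosylate in an intramolecular SN2 reaction, the closest known type being nitrile anion cyclisation to cyclobutanes. The cyclobutane, and with it the bicyclo[3.1.1]heptene, closes in the 4-exo-tet mode. C5 is inverted, which is what the trans arrangement built in steps 1 and 2 provides for, and C1 is untouched. The quaternary C6 is set in the transition state: the substituent that ends up syn to the three-carbon bridge eclipses the C1–C2 bond, so the slender linear C=C=N unit should take that place and the bulkier 2,2-dimethoxyethyl arm should point to the C7 side, and both C6 epimers of 10 converge on the same anion. The step needs substitution to beat E2 loss of the tosylate; allylic 1,2-strain with the ring methyl keeps the side chain pseudoaxial and hence the tosylate equatorial (no antiperiplanar hydrogen), and the base is consumed by the C–H next to the nitrile at −78 °C before warming.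

Step 7
Reactants: 12 bicyclic nitrile
Product: 14 [(1S,5S,6S)-6-(2,2-dimethoxyethyl)-2-methylbicyclo[3.1.1]hept-2-en-6-yl]methanol, via aldehyde 13 (not isolated)
Conditions: i-Bu2AlH, toluene, −78 → 0 °C; aq. tartaric acid, 0 °C; then NaBH4, MeOH, 0 °C
Reagents that add atoms: water, O
Why: Hydride addition to the nitrile stops at the aluminium aldimine, mild acid hydrolysis gives the non-enolisable aldehyde 13 with the acetal intact, and borohydride reduces it to the primary alcohol; no stereocentre changes.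

Step 8
Reactants: 14 hydroxy acetal
Product: 16 (1S,5S,6S)-2-methylspiro[bicyclo[3.1.1]hept-2-ene-6,3′-oxolan]-5′-one, via lactol 15 (not isolated)
Conditions: AcOH/THF/H2O, 40 °C; then TEMPO (cat.), PhI(OAc)2, CH2Cl2, rt
Reagents that add atoms: water, O
Why: Acetal hydrolysis with 5-exo closure of the neighbouring primary alcohol gives lactol 15, which the oxoammonium species of the TEMPO/PhI(OAc)2 system should oxidise to the γ-lactone without touching the alkene.

Step 9
Reactants: 16 spiro lactone; 17 (S)-3-bromo-2-methylpropanoic acid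
Product: 20 (1S,5S,6S,2′R,4″R)-2,4″-dimethyldispiro[bicyclo[3.1.1]hept-2-ene-6,4′-oxolane-2′,2″-oxolan]-5″-one, via dilithio homoenolate 18 (not isolated), via hydroxy keto acid 19 (not isolated)
Conditions: 17, n-BuLi (1 equiv) then LiC10H8 (2 equiv), THF, −78 °C; 16, −78 °C; 1 M HCl; then PPTS, CH2Cl2, 4 Å MS, rt
Reagents that add atoms: none
Why: Reductive lithiation of the lithium carboxylate of 17 gives a β-lithiated carboxylate (homoenolate equivalent) that should add once to the lactone carbonyl, and acid then closes the hydroxy keto acid by dehydrative spiroketal lactonisation under thermodynamic control, in which the methyl stereocentre brought in by 17 should steer the spiro carbon (tetrahydrofuran oxygen pseudoaxial by the anomeric effect, methyl and ring CH2 cis and pseudoequatorial), any minor spiro epimer being separated and re-equilibrated with acid.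

Step 10
Reactants: 20 spiroketal lactone
Product: 22 (1R,3S,5R,6S,2′R,4″R)-3-hydroxy-4″-methyl-2-methylidenedispiro[bicyclo[3.1.1]heptane-6,4′-oxolane-2′,2″-oxolan]-5″-one, via allylic hydroperoxide 21 (not isolated)
Conditions: O2, hν, tetraphenylporphyrin (cat.), CH2Cl2, 0 °C; then PPh3
Reagents that add atoms: oxygen, O=O
Why: Schenck ene reaction: singlet oxygen should attack the alkene from the face away from the C6 bridge, whose syn CH2O group covers the other face, remove a hydrogen from the C2 methyl group and so place the exocyclic methylene and the C3–O bond trans to C6, and triphenylphosphine reduces the hydroperoxide with retention.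

Step 11
Reactants: 23 methyl 2,2-dimethyl-3-oxobutanoate
Product: 24 methyl (3S)-3-hydroxy-2,2-dimethylbutanoate
Conditions: H2 (50 atm), RuCl2[(S)-BINAP] (cat.), MeOH, 50 °C
Reagents that add atoms: none
Why: Noyori asymmetric hydrogenation of the β-keto ester through its ruthenium chelate, for which the (S)-BINAP ligand should give the (S)-carbinol.

Step 12
Reactants: 24 hydroxy ester
Product: 25 methyl (3S)-3-[(tert-butyldimethylsilyl)oxy]-2,2-dimethylbutanoate
Conditions: TBSOTf, 2,6-lutidine, CH2Cl2, 0 °C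
Reagents that add atoms: tert-butyldimethylsilyl triflate, CC(C)(C)[Si](C)(C)OS(=O)(=O)C(F)(F)F
Why: Silylation of the hindered secondary alcohol with the silyl triflate protects it against self-acylation in the coupling.

Step 13
Reactants: 25 silyl ether ester
Product: 26 (3S)-3-[(tert-butyldimethylsilyl)oxy]-2,2-dimethylbutanoic acid
Conditions: LiOH, THF/MeOH/H2O, 60 °C; then 1 M HCl, 0 °C
Reagents that add atoms: lithium hydroxide, [Li+].[OH-]
Why: Saponification of the neopentyl-type methyl ester needs heat but should leave the silyl ether and the stereocentre (no α-hydrogen) intact.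

Step 14
Reactants: 22 allylic alcohol; 26 silyloxy acid
Product: 28 (1R,3S,5R,6S,2′R,4″R)-4″-methyl-2-methylidene-5″-oxodispiro[bicyclo[3.1.1]heptane-6,4′-oxolane-2′,2″-oxolan]-3-yl (3S)-3-[(tert-butyldimethylsilyl)oxy]-2,2-dimethylbutanoate, via mixed anhydride 27 (not isolated)
Conditions: 26, 2,4,6-Cl3C6H2COCl, Et3N, THF, rt; then 22, DMAP, toluene, rt → 40 °C
Reagents that add atoms: none
Why: Yamaguchi esterification: the mixed anhydride passes the hindered acyl group through an acylpyridinium ion to the allylic alcohol, whose C3 configuration is retained.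

Step 15
Reactants: 28 silyl-protected ester
Product: 29 target, (1R,3S,5R,6S,2′R,4″R)-4″-methyl-2-methylidene-5″-oxodispiro[bicyclo[3.1.1]heptane-6,4′-oxolane-2′,2″-oxolan]-3-yl (3S)-3-hydroxy-2,2-dimethylbutanoate
Conditions: HF·pyridine, pyridine/THF, 0 °C → rt
Reagents that add atoms: none
Why: Buffered fluoride should cleave the silyl ether without harming the allylic ester or the acyloxy ketal.

Compound list
1 | (S)-carvone, (5S)-2-methyl-5-(prop-1-en-2-yl)cyclohex-2-en-1-one | CC1=CC[C@@H](CC1=O)C(C)=C | starting material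
2 | 4,4-dimethoxybutanenitrile | N#CCCC(OC)OC | starting material
3 | 2-lithio-4,4-dimethoxybutanenitrile (lithiated nitrile) | [Li+].N#C[CH-]CC(OC)OC | intermediate
4 | lithium (3R,5S)-3-(1-cyano-3,3-dimethoxypropyl)-2-methyl-5-(prop-1-en-2-yl)cyclohex-1-en-1-olate | [Li+].CC1=C([O-])C[C@@H](C(C)=C)C[C@@H]1C(C#N)CC(OC)OC | intermediate
5 | (3R,5S)-3-(1-cyano-3,3-dimethoxypropyl)-2-methyl-5-(prop-1-en-2-yl)cyclohex-1-en-1-yl trifluoromethanesulfonate (both epimers at the cyano-bearing carbon) | CC1=C(OS(=O)(=O)C(F)(F)F)C[C@@H](C(C)=C)C[C@@H]1C(C#N)CC(OC)OC | intermediate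
6 | (3R,5S)-3-(1-cyano-3,3-dimethoxypropyl)-5-(1-hydroperoxy-1-methoxyethyl)-2-methylcyclohex-1-en-1-yl trifluoromethanesulfonate | CC1=C(OS(=O)(=O)C(F)(F)F)C[C@@H](C(C)(OC)OO)C[C@@H]1C(C#N)CC(OC)OC | intermediate
7 | (3R,5S)-5-acetoxy-3-(1-cyano-3,3-dimethoxypropyl)-2-methylcyclohex-1-en-1-yl trifluoromethanesulfonate | CC1=C(OS(=O)(=O)C(F)(F)F)C[C@@H](OC(C)=O)C[C@@H]1C(C#N)CC(OC)OC | intermediate
8 | (1R,5R)-5-(1-cyano-3,3-dimethoxypropyl)-4-methylcyclohex-3-en-1-yl acetate | CC1=CC[C@@H](OC(C)=O)C[C@@H]1C(C#N)CC(OC)OC | intermediate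
9 | 2-[(1R,5R)-5-hydroxy-2-methylcyclohex-2-en-1-yl]-4,4-dimethoxybutanenitrile | CC1=CC[C@@H](O)C[C@@H]1C(C#N)CC(OC)OC | intermediate
10 | (1R,5R)-5-(1-cyano-3,3-dimethoxypropyl)-4-methylcyclohex-3-en-1-yl 4-methylbenzenesulfonate | CC1=CC[C@@H](OS(=O)(=O)c2ccc(C)cc2)C[C@@H]1C(C#N)CC(OC)OC | intermediate
11 | lithiated nitrile (N-lithio keteniminate) of 10 | [Li+].CC1=CC[C@@H](OS(=O)(=O)c2ccc(C)cc2)C[C@@H]1[C-](C#N)CC(OC)OC | intermediate
12 | (1S,5S,6S)-6-(2,2-dimethoxyethyl)-2-methylbicyclo[3.1.1]hept-2-ene-6-carbonitrile | CC1=CC[C@H]2C[C@@H]1[C@]2(C#N)CC(OC)OC | intermediate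
13 | (1S,5S,6S)-6-(2,2-dimethoxyethyl)-2-methylbicyclo[3.1.1]hept-2-ene-6-carbaldehyde | CC1=CC[C@H]2C[C@@H]1[C@]2(C=O)CC(OC)OC | intermediate
14 | [(1S,5S,6S)-6-(2,2-dimethoxyethyl)-2-methylbicyclo[3.1.1]hept-2-en-6-yl]methanol | CC1=CC[C@H]2C[C@@H]1[C@]2(CO)CC(OC)OC | intermediate
15 | (1S,5S,6S)-2-methylspiro[bicyclo[3.1.1]hept-2-ene-6,3′-oxolan]-5′-ol (lactol, both anomers) | CC1=CC[C@H]2C[C@@H]1[C@@]21COC(O)C1 | intermediate
16 | (1S,5S,6S)-2-methylspiro[bicyclo[3.1.1]hept-2-ene-6,3′-oxolan]-5′-one | CC1=CC[C@H]2C[C@@H]1[C@@]21COC(=O)C1 | intermediate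
17 | (S)-3-bromo-2-methylpropanoic acid | BrC[C@@H](C)C(=O)O | starting material
18 | lithium 3-lithio-2-methylpropanoate (from 17, stereocentre untouched) | [Li+].[Li+].[CH2-][C@@H](C)C([O-])=O | intermediate
19 | (2R)-5-[(1S,5S,6S)-6-(hydroxymethyl)-2-methylbicyclo[3.1.1]hept-2-en-6-yl]-2-methyl-4-oxopentanoic acid | CC1=CC[C@H]2C[C@@H]1[C@]2(CO)CC(=O)C[C@@H](C)C(O)=O | intermediate
20 | (1S,5S,6S,2′R,4″R)-2,4″-dimethyldispiro[bicyclo[3.1.1]hept-2-ene-6,4′-oxolane-2′,2″-oxolan]-5″-one | CC1=CC[C@H]2C[C@@H]1[C@@]21CO[C@@]2(C[C@@H](C)C(=O)O2)C1 | intermediate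
21 | (1R,3S,5R,6S,2′R,4″R)-3-hydroperoxy-4″-methyl-2-methylidenedispiro[bicyclo[3.1.1]heptane-6,4′-oxolane-2′,2″-oxolan]-5″-one | C=C1[C@@H](OO)C[C@H]2C[C@@H]1[C@@]21CO[C@@]2(C[C@@H](C)C(=O)O2)C1 | intermediate
22 | (1R,3S,5R,6S,2′R,4″R)-3-hydroxy-4″-methyl-2-methylidenedispiro[bicyclo[3.1.1]heptane-6,4′-oxolane-2′,2″-oxolan]-5″-one | C=C1[C@@H](O)C[C@H]2C[C@@H]1[C@@]21CO[C@@]2(C[C@@H](C)C(=O)O2)C1 | intermediate
23 | methyl 2,2-dimethyl-3-oxobutanoate | COC(=O)C(C)(C)C(C)=O | starting material
24 | methyl (3S)-3-hydroxy-2,2-dimethylbutanoate | COC(=O)C(C)(C)[C@H](C)O | intermediate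
25 | methyl (3S)-3-[(tert-butyldimethylsilyl)oxy]-2,2-dimethylbutanoate | COC(=O)C(C)(C)[C@H](C)O[Si](C)(C)C(C)(C)C | intermediate
26 | (3S)-3-[(tert-butyldimethylsilyl)oxy]-2,2-dimethylbutanoic acid | OC(=O)C(C)(C)[C@H](C)O[Si](C)(C)C(C)(C)C | intermediate
27 | mixed anhydride of 26 with 2,4,6-trichlorobenzoic acid | O=C(OC(=O)C(C)(C)[C@H](C)O[Si](C)(C)C(C)(C)C)c1c(Cl)cc(Cl)cc1Cl | intermediate
28 | (1R,3S,5R,6S,2′R,4″R)-4″-methyl-2-methylidene-5″-oxodispiro[bicyclo[3.1.1]heptane-6,4′-oxolane-2′,2″-oxolan]-3-yl (3S)-3-[(tert-butyldimethylsilyl)oxy]-2,2-dimethylbutanoate | C=C1[C@@H](OC(=O)C(C)(C)[C@H](C)O[Si](C)(C)C(C)(C)C)C[C@H]2C[C@@H]1[C@@]21CO[C@@]2(C[C@@H](C)C(=O)O2)C1 | intermediate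
29 | (1R,3S,5R,6S,2′R,4″R)-4″-methyl-2-methylidene-5″-oxodispiro[bicyclo[3.1.1]heptane-6,4′-oxolane-2′,2″-oxolan]-3-yl (3S)-3-hydroxy-2,2-dimethylbutanoate | C=C1[C@@H](OC(=O)C(C)(C)[C@H](C)O)C[C@H]2C[C@@H]1[C@@]21CO[C@@]2(C[C@@H](C)C(=O)O2)C1 | target

Total step count: 15 (12 on the main line, 3 for the acid side chain).
Longest linear sequence: 12 steps (steps 1–10, 14 and 15) from (S)-carvone.

Steps most likely to fail

Step 6 (key step). E2 loss of the tosylate or intermolecular alkylation may outrun the strained 4-exo-tet closure, and the two faces of the planar nitrile anion may not be told apart well enough at C6. The fallback sets out from 1 and returns at 14; it closes the same C5–C6 bond first and sets C6 afterwards on the rigid bicycle. Mukaiyama–Michael addition of commercial 1-(tert-butyldimethylsilyloxy)-1-methoxyethene to 1 (TBSOTf cat., CH2Cl2, −78 °C) should give, again anti to the isopropenyl group, the silyl enol ether methyl 2-[(1R,5S)-3-(tert-butyldimethylsilyloxy)-2-methyl-5-(prop-1-en-2-yl)cyclohex-2-en-1-yl]acetate F1. CsF and PhNTf2 in DME convert it into the enol triflate methyl 2-[(1R,5S)-2-methyl-5-(prop-1-en-2-yl)-3-(trifluoromethanesulfonyloxy)cyclohex-2-en-1-yl]acetate F2. Ozonolysis and Criegee rearrangement as in step 2 give the acetate methyl 2-[(1R,5S)-5-acetoxy-2-methyl-3-(trifluoromethanesulfonyloxy)cyclohex-2-en-1-yl]acetate F3, and palladium/formate reduction as in step 3 gives the alkene methyl 2-[(1R,5R)-5-acetoxy-2-methylcyclohex-2-en-1-yl]acetate F4. K2CO3 in methanol gives the alcohol methyl 2-[(1R,5R)-5-hydroxy-2-methylcyclohex-2-en-1-yl]acetate F5, and TsCl/Et3N the tosylate methyl 2-[(1R,5R)-2-methyl-5-(tosyloxy)cyclohex-2-en-1-yl]acetate F6. LiN(i-Pr)2 then closes the cyclobutane through the less hindered ester enolate, with no stereocentre to control at C6, to methyl (1R,5S)-2-methylbicyclo[3.1.1]hept-2-ene-6-carboxylate F7. A second enolisation (LiN(i-Pr)2, THF/DMPU) and alkylation with 2-bromo-1,1-dimethoxyethane, which should approach the exocyclic enolate from the open C7 side, gives methyl (1S,5S,6S)-6-(2,2-dimethoxyethyl)-2-methylbicyclo[3.1.1]hept-2-ene-6-carboxylate F8. LiAlH4 reduction of F8 gives 14.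

Step 1. The lithiated nitrile may add to the carbonyl group (1,2-addition) or act as a base toward the enone, and capture of the hindered enolate may be incomplete. The fallback sets out from 1 and returns at 5; the donor is changed to a silyl ketene acetal, which can only add in the conjugate sense. Methyl 4,4-dimethoxybutanoate (LiN(i-Pr)2, Me3SiCl) gives trimethyl[(1,4,4-trimethoxybut-1-en-1-yl)oxy]silane F9. Fluoride-catalysed (TASF) Mukaiyama–Michael addition of F9 to 1 should deliver the trimethylsilyl enol ether methyl 2-[(1R,5S)-2-methyl-5-(prop-1-en-2-yl)-3-(trimethylsilyloxy)cyclohex-2-en-1-yl]-4,4-dimethoxybutanoate F10. CsF/PhNTf2 gives the enol triflate methyl 2-[(1R,5S)-2-methyl-5-(prop-1-en-2-yl)-3-(trifluoromethanesulfonyloxy)cyclohex-2-en-1-yl]-4,4-dimethoxybutanoate F11. AlMe3/NH4Cl turns the ester into the primary amide 2-[(1R,5S)-2-methyl-5-(prop-1-en-2-yl)-3-(trifluoromethanesulfonyloxy)cyclohex-2-en-1-yl]-4,4-dimethoxybutanamide F12, and dehydration with (CF3CO)2O/pyridine gives 5.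

Step 9. The strongly basic sp3 organolithium may enolise lactone 16 instead of adding, or add a second time after ring opening of the adduct. The fallback sets out from 16 and returns at 20; it uses a less basic vinyl dianion and sets the methyl stereocentre by conjugate reduction instead of bringing it in. Lithium (Z)-3-lithio-2-methylacrylate, from (Z)-3-bromo-2-methylacrylic acid and n-BuLi (2 equiv) at −100 °C, is added to 16 and the adduct is closed with acid to the spiro butenolide (1S,5S,6S,2′S)-2,4″-dimethyldispiro[bicyclo[3.1.1]hept-2-ene-6,4′-oxolane-2′,2″-oxol-3″-en]-5″-one F13. Conjugate reduction with [(Ph3P)CuH]6 and protonation of the enolate from the face of the tetrahydrofuran oxygen should place the methyl group cis to the ring CH2 and give 20, spiro epimers being separated and equilibrated as in the main route.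

Further compounds
F1 | step 6 | methyl 2-[(1R,5S)-3-(tert-butyldimethylsilyloxy)-2-methyl-5-(prop-1-en-2-yl)cyclohex-2-en-1-yl]acetate | CC1=C(O[Si](C)(C)C(C)(C)C)C[C@@H](C(C)=C)C[C@@H]1CC(=O)OC
F2 | step 6 | methyl 2-[(1R,5S)-2-methyl-5-(prop-1-en-2-yl)-3-(trifluoromethanesulfonyloxy)cyclohex-2-en-1-yl]acetate | CC1=C(OS(=O)(=O)C(F)(F)F)C[C@@H](C(C)=C)C[C@@H]1CC(=O)OC
F3 | step 6 | methyl 2-[(1R,5S)-5-acetoxy-2-methyl-3-(trifluoromethanesulfonyloxy)cyclohex-2-en-1-yl]acetate | CC1=C(OS(=O)(=O)C(F)(F)F)C[C@@H](OC(C)=O)C[C@@H]1CC(=O)OC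
F4 | step 6 | methyl 2-[(1R,5R)-5-acetoxy-2-methylcyclohex-2-en-1-yl]acetate | CC1=CC[C@@H](OC(C)=O)C[C@@H]1CC(=O)OC
F5 | step 6 | methyl 2-[(1R,5R)-5-hydroxy-2-methylcyclohex-2-en-1-yl]acetate | CC1=CC[C@@H](O)C[C@@H]1CC(=O)OC
F6 | step 6 | methyl 2-[(1R,5R)-2-methyl-5-(tosyloxy)cyclohex-2-en-1-yl]acetate | CC1=CC[C@@H](OS(=O)(=O)c2ccc(C)cc2)C[C@@H]1CC(=O)OC
F7 | step 6 | methyl (1R,5S)-2-methylbicyclo[3.1.1]hept-2-ene-6-carboxylate (either C6 epimer) | CC1=CC[C@H]2C[C@@H]1C2C(=O)OC
F8 | step 6 | methyl (1S,5S,6S)-6-(2,2-dimethoxyethyl)-2-methylbicyclo[3.1.1]hept-2-ene-6-carboxylate | CC1=CC[C@H]2C[C@@H]1[C@]2(C(=O)OC)CC(OC)OC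
F9 | step 1 | trimethyl[(1,4,4-trimethoxybut-1-en-1-yl)oxy]silane | COC(=CCC(OC)OC)O[Si](C)(C)C
F10 | step 1 | methyl 2-[(1R,5S)-2-methyl-5-(prop-1-en-2-yl)-3-(trimethylsilyloxy)cyclohex-2-en-1-yl]-4,4-dimethoxybutanoate | CC1=C(O[Si](C)(C)C)C[C@@H](C(C)=C)C[C@@H]1C(C(=O)OC)CC(OC)OC
F11 | step 1 | methyl 2-[(1R,5S)-2-methyl-5-(prop-1-en-2-yl)-3-(trifluoromethanesulfonyloxy)cyclohex-2-en-1-yl]-4,4-dimethoxybutanoate | CC1=C(OS(=O)(=O)C(F)(F)F)C[C@@H](C(C)=C)C[C@@H]1C(C(=O)OC)CC(OC)OC
F12 | step 1 | 2-[(1R,5S)-2-methyl-5-(prop-1-en-2-yl)-3-(trifluoromethanesulfonyloxy)cyclohex-2-en-1-yl]-4,4-dimethoxybutanamide | CC1=C(OS(=O)(=O)C(F)(F)F)C[C@@H](C(C)=C)C[C@@H]1C(C(N)=O)CC(OC)OC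
F13 | step 9 | (1S,5S,6S,2′S)-2,4″-dimethyldispiro[bicyclo[3.1.1]hept-2-ene-6,4′-oxolane-2′,2″-oxol-3″-en]-5″-one | CC1=CC[C@H]2C[C@@H]1[C@@]21CO[C@@]2(C=C(C)C(=O)O2)C1
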